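**Assumption:** Angustone B has no stereogenic centre or stereogenic alkene (the prenyl olefin is gem-dimethyl, the chromene olefin is endocyclic), so it is achiral and no enantiocontrol is needed.

## Retrosynthetic overview

1. Angustone B ⇐ tri-MOM isoflavone **17** (global deprotection) ⇐ Suzuki–Miyaura coupling forming C3–C1′ from 3-iodochromone **10** (A/C rings) and chromenyl boronate **16** (B/D rings).
2. **10** ⇐ enaminone/I2 ring closure of o-hydroxyacetophenone **7**. The hydroxyl that becomes O1 is installed by ketone-directed Ir C–H borylation/oxidation of **6** (new step). Ketone **6** has only one ortho C–H, so 6- versus 8-prenyl ambiguity cannot arise.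
3. **6** ⇐ resorcinol by two successive directed ortho-metalations: prenyl between the two OMOM groups, then acetyl.
4. **16** ⇐ ortho-lithiation/borylation of MOM-protected 2,2-dimethylchromen-5-ol, made from cyclohexane-1,3-dione and prenal (Knoevenagel/oxa-6π) followed by dehydrogenative aromatisation.
5. Ring order: D (pyran) then B (aromatisation) in one branch; A is carried from resorcinol and C (pyranone) is closed just before the coupling.

## Route

### Branch A (A/C rings)

**Step 1**
Reactants: **1** resorcinol
Product: **2** 1,3-bis(methoxymethoxy)benzene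
Conditions: NaH, MOMCl, DMF, 0 °C → rt
Reagents that add atoms: chloromethyl methyl ether, COCCl
Why: Williamson-type O-alkylation of both phenoxides installs the MOM groups that serve as ortho-directing groups and as final protecting groups.

**Step 2**
Reactants: **2**; **3** prenyl bromide (1-bromo-3-methylbut-2-ene)
Product: **4** 1,3-bis(methoxymethoxy)-2-(3-methylbut-2-en-1-yl)benzene
Conditions: n-BuLi, THF, 0 °C → rt; CuBr·SMe2, then **3**, −40 °C → rt
Reagents that add atoms: none other than reactant **3** (CC(C)=CCBr)
Why: Directed ortho-metalation occurs at C2, doubly activated by the flanking OMOM groups, and the aryl cuprate is alkylated at the primary carbon (SN2) to give the linear prenyl group.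

**Step 3**
Reactants: **4**; **5** N-methoxy-N-methylacetamide
Product: **6** 1-[2,4-bis(methoxymethoxy)-3-(3-methylbut-2-en-1-yl)phenyl]ethan-1-one
Conditions: n-BuLi, TMEDA, THF, 0 °C; then **5**, −78 → 0 °C
Reagents that add atoms: none other than reactant **5** (CON(C)C(C)=O)
Why: A second OMOM-directed ortho-lithiation at C4 (C4 and C6 are equivalent) followed by Weinreb amide acylation gives the methyl ketone without over-addition.

**Step 4**
Reactants: **6**
Product: **7** 1-[6-hydroxy-2,4-bis(methoxymethoxy)-3-(3-methylbut-2-en-1-yl)phenyl]ethan-1-one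
Conditions: [Ir(OMe)(cod)]2 (2.5 mol%), P[3,5-(CF3)2C6H3]3 (10 mol%), B2pin2 (1.3 equiv), methylcyclohexane, 80 °C; then THF/H2O, NaBO3·4H2O, rt (one pot; ortho-Bpin ketone not isolated)
Reagents that add atoms: sodium perborate, [Na+].[O-]OB=O (supplies the phenolic O); bis(pinacolato)diboron, CC1(C)OB(OC1(C)C)B1OC(C)(C)C(C)(C)O1 (Bpin is transient, not retained)
Why: Proposed new method: a one-pot ketone-directed Ir ortho-C–H borylation/oxidation used as a non-acidic C–H hydroxylation. The acetyl oxygen binds an Ir(III)(Bpin)3 fragment carrying a single labile, electron-poor phosphine (two cis sites free) and delivers it through a five-membered iridacycle to the only ortho C–H (C6′). C–B reductive elimination gives a C=O→B-stabilised aryl boronate, which perborate oxidises with retention to the chelated phenol. The other ring C–H (C5′) lacks a five-membered chelate path, and the trisubstituted olefin and MOM acetals should be inert to neutral Ir–boryl conditions. The closest known reaction is carbonyl-directed Ir ortho-borylation of simple benzoates and aryl ketones; it has not been shown on a tetrasubstituted, electron-rich, olefin- and acetal-bearing acetophenone, nor used to complete a phloroglucinol-type ring.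

**Step 5**
Reactants: **7**; **8** N,N-dimethylformamide dimethyl acetal
Product: **9** (E)-3-(dimethylamino)-1-[6-hydroxy-2,4-bis(methoxymethoxy)-3-(3-methylbut-2-en-1-yl)phenyl]prop-2-en-1-one
Conditions: DMF-DMA (3 equiv), toluene, 90 °C
Reagents that add atoms: none other than reactant **8** (COC(OC)N(C)C)
Why: Condensation of the methyl ketone with the amide acetal gives the E-enaminone (vinylogous amide), which supplies C2 of the chromone.

**Step 6**
Reactants: **9**
Product: **10** 3-iodo-5,7-bis(methoxymethoxy)-6-(3-methylbut-2-en-1-yl)-4H-chromen-4-one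
Conditions: I2 (1.1 equiv), pyridine, CHCl3, 0 °C → rt; aq. Na2S2O3
Reagents that add atoms: iodine, II
Why: Iodination of the highly nucleophilic enaminone α-carbon, 6-endo attack of the free phenol on the iminium and loss of Me2NH give the 3-iodochromone (iodocyclisation of o-hydroxyaryl enaminones); the enaminone outcompetes the prenyl olefin for a near-stoichiometric amount of I2.

### Branch B (B/D rings)

**Step 7**
Reactants: **11** cyclohexane-1,3-dione; **12** 3-methylbut-2-enal
Product: **13** 2,2-dimethyl-2,6,7,8-tetrahydro-5H-chromen-5-one
Conditions: ethylenediammonium diacetate (10 mol%), MeOH, rt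
Reagents that add atoms: none other than reactants **11** and **12**
Why: Knoevenagel condensation gives a 1-oxatriene that closes by oxa-6π electrocyclisation (formal [3+3]), fixing the oxygen pattern of the angular chromene unambiguously.

**Step 8**
Reactants: **13**
Product: **14** 2,2-dimethyl-2H-chromen-5-ol
Conditions: LDA, THF, −78 °C; PhSeCl; then 30% H2O2, pyridine, CH2Cl2, 0 °C → rt
Reagents that add atoms: none retained (phenylselenenyl chloride, Cl[Se]c1ccccc1, adds SePh transiently)
Why: Kinetic α′-selenation at C6 and selenoxide syn-elimination give a cross-conjugated dienone that tautomerises to the phenol (dehydrogenative aromatisation).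

**Step 9**
Reactants: **14**
Product: **15** 5-(methoxymethoxy)-2,2-dimethyl-2H-chromene
Conditions: MOMCl, i-Pr2NEt, CH2Cl2, 0 °C → rt
Reagents that add atoms: chloromethyl methyl ether, COCCl
Why: Phenol O-alkylation installs the directing and protecting group for the next step.

**Step 10**
Reactants: **15**
Product: **16** 2-[5-(methoxymethoxy)-2,2-dimethyl-2H-chromen-6-yl]-4,4,5,5-tetramethyl-1,3,2-dioxaborolane
Conditions: n-BuLi, TMEDA, THF, −20 → 0 °C; then i-PrOBpin, −78 °C → rt
Reagents that add atoms: 2-isopropoxy-4,4,5,5-tetramethyl-1,3,2-dioxaborolane, CC(C)OB1OC(C)(C)C(C)(C)O1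
Why: OMOM-directed ortho-lithiation can only occur at C6 (the other ortho position is the ring fusion) and the aryllithium is trapped as the pinacol boronate.

### Union and end game

**Step 11**
Reactants: **10**; **16**
Product: **17** 5,7-bis(methoxymethoxy)-3-[5-(methoxymethoxy)-2,2-dimethyl-2H-chromen-6-yl]-6-(3-methylbut-2-en-1-yl)-4H-chromen-4-one
Conditions: Pd(dppf)Cl2·CH2Cl2 (5 mol%), 2 M aq. Na2CO3, DME, 80 °C, degassed
Reagents that add atoms: none
Why: Suzuki–Miyaura coupling of the vinylogous-ester C3–I bond with the mono-ortho-substituted aryl boronate forms the C3–C1′ bond under mild carbonate conditions that the chromone, MOM ethers and both olefins tolerate.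

**Step 12**
Reactants: **17**
Product: **18** Angustone B, 5,7-dihydroxy-3-(5-hydroxy-2,2-dimethyl-2H-chromen-6-yl)-6-(3-methylbut-2-en-1-yl)-4H-chromen-4-one
Conditions: 3 M aq. HCl, MeOH/THF, 45 °C, stopped at full conversion
Reagents that add atoms: none
Why: Acid-catalysed acetal hydrolysis removes all three MOM groups; dilute acid and moderate temperature are chosen to keep the prenyl group from cyclising onto the flanking phenols and to spare the chromene.

## Compound list

1 | resorcinol | Oc1cccc(O)c1 | starting material
2 | 1,3-bis(methoxymethoxy)benzene | COCOc1cccc(OCOC)c1 | intermediate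
3 | prenyl bromide | CC(C)=CCBr | starting material
4 | 1,3-bis(methoxymethoxy)-2-(3-methylbut-2-en-1-yl)benzene | COCOc1cccc(OCOC)c1CC=C(C)C | intermediate
5 | N-methoxy-N-methylacetamide | CON(C)C(C)=O | starting material
6 | 1-[2,4-bis(methoxymethoxy)-3-(3-methylbut-2-en-1-yl)phenyl]ethan-1-one | CC(=O)c1ccc(OCOC)c(CC=C(C)C)c1OCOC | intermediate
7 | 1-[6-hydroxy-2,4-bis(methoxymethoxy)-3-(3-methylbut-2-en-1-yl)phenyl]ethan-1-one | CC(=O)c1c(O)cc(OCOC)c(CC=C(C)C)c1OCOC | intermediate
8 | N,N-dimethylformamide dimethyl acetal | COC(OC)N(C)C | starting material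
9 | (E)-3-(dimethylamino)-1-[6-hydroxy-2,4-bis(methoxymethoxy)-3-(3-methylbut-2-en-1-yl)phenyl]prop-2-en-1-one | CN(C)/C=C/C(=O)c1c(O)cc(OCOC)c(CC=C(C)C)c1OCOC | intermediate
10 | 3-iodo-5,7-bis(methoxymethoxy)-6-(3-methylbut-2-en-1-yl)-4H-chromen-4-one | O=c1c(I)coc2cc(OCOC)c(CC=C(C)C)c(OCOC)c12 | intermediate
11 | cyclohexane-1,3-dione | O=C1CCCC(=O)C1 | starting material
12 | 3-methylbut-2-enal | CC(C)=CC=O | starting material
13 | 2,2-dimethyl-2,6,7,8-tetrahydro-5H-chromen-5-one | CC1(C)C=CC2=C(O1)CCCC2=O | intermediate
14 | 2,2-dimethyl-2H-chromen-5-ol | CC1(C)C=Cc2c(O)cccc2O1 | intermediate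
15 | 5-(methoxymethoxy)-2,2-dimethyl-2H-chromene | COCOc1cccc2OC(C)(C)C=Cc12 | intermediate
16 | 2-[5-(methoxymethoxy)-2,2-dimethyl-2H-chromen-6-yl]-4,4,5,5-tetramethyl-1,3,2-dioxaborolane | COCOc1c(B3OC(C)(C)C(C)(C)O3)ccc2OC(C)(C)C=Cc12 | intermediate
17 | 5,7-bis(methoxymethoxy)-3-[5-(methoxymethoxy)-2,2-dimethyl-2H-chromen-6-yl]-6-(3-methylbut-2-en-1-yl)-4H-chromen-4-one | COCOc1c(-c3coc4cc(OCOC)c(CC=C(C)C)c(OCOC)c4c3=O)ccc2OC(C)(C)C=Cc12 | intermediate
18 | Angustone B | CC(C)=CCc1c(O)cc2occ(-c3ccc4c(c3O)C=CC(C)(C)O4)c(=O)c2c1O | target

## Summary

**Total step count:** 12 (one-pot operations counted as one step).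
**Longest linear sequence:** 8 (steps 1–6, 11, 12); the other branch is 6 (steps 7–10, 11, 12).

**Steps most likely to fail, with fallbacks**

1. **Step 4 (proposed new ketone-directed C–H borylation/oxidation).** Risks are weak ketone direction on a crowded electron-rich ring, Ir–H chemistry at the prenyl olefin, and Dakin-type over-oxidation. Fallback (known chemistry): introduce the third oxygen before the prenyl group.
   - Sterically controlled Ir/dtbpy C5-borylation–oxidation of **2** gives 3,5-bis(methoxymethoxy)phenol.
   - O-TIPS protection, ortho-lithiation/prenylation between the two OMOM groups, and desilylation give 3,5-bis(methoxymethoxy)-4-prenylphenol, whose two ortho positions are equivalent.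
   - MgCl2/Et3N/paraformaldehyde ortho-formylation, MeMgBr addition and MnO2 oxidation then converge on **7**.

2. **Step 12 (acidic removal of three MOM groups next to a prenyl group and a chromene).** The risk is acid-catalysed cyclisation of the prenyl group onto the 5- or 7-OH. Fallback: run the whole route with SEM ethers in place of MOM (they also direct ortho-lithiation) and unmask at the end with fluoride (TBAF, DMPU, heat) under non-acidic conditions.

3. **Step 6 (I2 cyclisation in the presence of the prenyl olefin).** The risk is competing iodo-functionalisation of the alkene. Fallback: avoid electrophilic halogen by the deoxybenzoin approach.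
   - Protect the 6′-OH of **7** as a silyl ether.
   - Pd-catalysed ketone α-arylation with the 6-bromo analogue of **15** (same aryllithium quenched with a Br+ source) forms the C3–C1′ bond.
   - Desilylation and DMF-DMA one-carbon insertion/cyclisation give **17** directly.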